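**Retrosynthetic overview**
1. Target 21 ⇐ tetraol 20 by selective triacetylation (the hindered axial C4–OH stays free); 20 ⇐ lactone acetate 19 by LiAlH4.
2. Cyclopropane last: the C7–C8 bond of 19 comes from decarboxylative homoallyl → cyclopropylcarbinyl cation closure of norbornene acid 18, with acetate capture at C11.
3. Key disconnection: ring A and the bicyclo[2.2.1]heptene are formed together (C1–C6 and C7–C9 bonds) by intramolecular Diels–Alder reaction of a cyclopentadiene, released in situ from a tertiary allylic silyl ether, onto an (E)-alkylidene γ-lactone (14 → 16).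
4. Dienophile lactone 14 ⇐ epoxy alcohol 10 (phosphonoacetate opening, lactonisation, olefination with ethyl glyoxylate) ⇐ Sharpless kinetic resolution of allylic alcohol 9.
5. 9 ⇐ isobutyronitrile + 3-methylcyclopent-2-enone + vinylmagnesium bromide. Ring order: temporary γ-lactone → ring A + norbornene (one step) → cyclopropane.

Assumption: compounds 5–14 are carried as about 1:1 mixtures of epimers at the silyloxy-bearing ring carbon, a stereocentre that is erased in step 6; their SMILES leave it unspecified.
Locants C1–C11 in the text are those of the target skeleton: C1 quaternary apex, C2 CMe2, C3 CH–OAc, C4 CH–OH, C5 CH2, C6 C–CH2OAc, C7–C9 cyclopropane (C8 bears the methyl), C10 CH2 bridge, C11 CH–OAc bridge.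

**Step 1**
Reactants: 1 isobutyronitrile; 2 3-methylcyclopent-2-en-1-one
Product: 5 2-methyl-2-[3-methyl-1-(triethylsilyloxy)cyclopent-2-en-1-yl]propanenitrile (racemic), via lithiated isobutyronitrile 3 (not isolated), via lithium alkoxide 4 (not isolated)
Conditions: LiN(i-Pr)2, THF, −78 °C; then 2; then Et3SiCl, −78 → 23 °C
Reagents that add atoms: chlorotriethylsilane CC[Si](Cl)(CC)CC
Why: Kinetic 1,2-addition of the lithiated nitrile to the enone carbonyl (the β-carbon is fully substituted) makes the bond between the future C2 and C1, and in situ O-silylation blocks retro-addition and leaves a latent cyclopentadiene whose carbinol stereocentre is irrelevant.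

**Step 2**
Reactants: 5 silyloxy nitrile
Product: 7 2-methyl-2-[3-methyl-1-(triethylsilyloxy)cyclopent-2-en-1-yl]propanal, via N-aluminio aldimine 6 (not isolated)
Conditions: i-Bu2AlH, PhMe, −78 °C; then H2O, aq. potassium sodium tartrate, SiO2, 0 → 23 °C
Reagents that add atoms: water O
Why: Nitrile-to-aldehyde reduction stops at the N-aluminio aldimine of this hindered α-quaternary nitrile, and mild hydrolysis gives the non-enolisable aldehyde without touching the silyl ether.

**Step 3**
Reactants: 7 aldehyde; 8 vinylmagnesium bromide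
Product: 9 4-methyl-4-[3-methyl-1-(triethylsilyloxy)cyclopent-2-en-1-yl]pent-1-en-3-ol (racemic at C3 of the pentenol)
Conditions: CH2=CHMgBr, THF, −78 → 0 °C; then H2O
Reagents that add atoms: none
Why: Grignard 1,2-addition to the neopentyl aldehyde gives the secondary allylic alcohol as a racemate at the new carbinol centre, which is resolved in the next step.

**Step 4**
Reactants: 9 racemic allylic alcohol
Product: 10 (1R)-2-methyl-2-[3-methyl-1-(triethylsilyloxy)cyclopent-2-en-1-yl]-1-[(2S)-oxiran-2-yl]propan-1-ol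
Conditions: Ti(Oi-Pr)4 (0.2 equiv), D-(−)-diisopropyl tartrate (0.25 equiv), t-BuOOH (0.6 equiv), 4 Å molecular sieves, CH2Cl2, −20 °C
Reagents that add atoms: tert-butyl hydroperoxide CC(C)(C)OO
Why: Sharpless kinetic resolution epoxidises the (3S)-alcohols fast with D-(−)-tartrate and with the usual erythro selectivity, so one operation sets the absolute configuration of the future C3 and C4 oxygens (yield at most 50 %), while the silyl-protected ring alkene and the (3R)-alcohols do not react.

**Step 5**
Reactants: 10 epoxy alcohol; 11 triethyl phosphonoacetate; 12 ethyl glyoxylate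
Product: 14 ethyl (2E)-2-[(5S)-5-{(1R)-1-hydroxy-2-methyl-2-[3-methyl-1-(triethylsilyloxy)cyclopent-2-en-1-yl]propyl}-2-oxooxolan-3-ylidene]acetate, via phosphono lactone 13 (not isolated)
Conditions: NaH (1.1 equiv), 11 (1.15 equiv), 1,2-dimethoxyethane, 0 °C; then 10, 85 °C; then 12, 0 °C
Reagents that add atoms: none
Why: The phosphonoacetate anion opens the terminal epoxide at CH2, the liberated alkoxide lactonises onto the ester with the epoxide stereocentre retained, and the resulting α-phosphono lactone anion undergoes Horner–Wadsworth–Emmons olefination with the glyoxylate to give mainly the (E)-alkylidene lactone, which is purified by chromatography.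

**Step 6**
Reactants: 14 (E)-alkylidene lactone
Product: 16 ethyl 6-carboxy-3,4-dihydroxy-2,2,9-trimethyltricyclo[6.2.1.0^1,6]undec-9-ene-7-carboxylate 6,4-lactone (ester endo; lactone carbonyl exo), via cyclopentadiene 15 (not isolated)
Conditions: camphorsulfonic acid (10 mol %), PhMe (0.01 M), 0 → 23 °C; then Et3N (0.2 equiv), BHT, 90 °C
Reagents that add atoms: none
Why: Acid ionises the tertiary allylic silyl ether and E1 proton loss followed by 1,5-hydrogen shifts gives the 1-alkyl-3-methylcyclopentadiene, whose intramolecular Diels–Alder reaction with the doubly activated alkylidene lactone closes ring A and the norbornene in one operation; the γ-lactone bridge forces the C6 carboxyl cis to the C4 oxygen, and the transition state with the s-cis-locked lactone carbonyl exo and the ester endo puts the tether CH2 endo, which fixes C1, C7 and C9 relative to C6.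

**Step 7**
Reactants: 16 Diels–Alder adduct
Product: 18 6-carboxy-3,4-dihydroxy-2,2,9-trimethyltricyclo[6.2.1.0^1,6]undec-9-ene-7-carboxylic acid 6,4-lactone, via ring-opened dilithium salt 17 (not isolated)
Conditions: LiOH, THF–H2O, 40 °C; then 1 M HCl to pH 2, 23 °C
Reagents that add atoms: lithium hydroxide [Li+].[OH-]
Why: Saponification frees the carboxylic acid (the lactone may open but the 1,3-diaxial hydroxy acid relactonises on acidification), and any epimerisation next to the carboxyl is harmless because that centre is planarised in step 8.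

**Step 8**
Reactants: 18 norbornene acid
Product: 19 11-(acetyloxy)-3,4-dihydroxy-2,2,8-trimethyltetracyclo[6.2.1.0^1,6.0^7,9]undecane-6-carboxylic acid 6,4-lactone
Conditions: graphite anode, Pt cathode, undivided cell, AcOH, KOAc (0.3 equiv), constant current, 20 °C
Reagents that add atoms: acetic acid CC(=O)O
Why: Hofer–Moest (non-Kolbe) anodic decarboxylation gives the 5-norbornen-2-yl cation, the trisubstituted alkene closes onto it from the endo side (homoallyl to cyclopropylcarbinyl cation), and acetate adds to the nortricyclyl cation at C11 from the exo face, anti to the new C7–C8 bond, which places the acetoxy group syn to the CH2 bridge as in the target.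

**Step 9**
Reactants: 19 lactone acetate
Product: 20 (1S,3R,4S,6S,7R,8R,9R,10R)-6-(hydroxymethyl)-2,2,9-trimethyltetracyclo[6.2.1.0^1,6.0^7,9]undecane-3,4,10-triol (the tri-O-deacetyl target)
Conditions: LiAlH4, THF, 0 → 66 °C; then H2O, aq. NaOH
Reagents that add atoms: none
Why: Hydride reduction opens the lactone to the C6 hydroxymethyl and the C4 hydroxyl (cis by construction) and cleaves the acetate, with no stereocentre affected.

**Step 10**
Reactants: 20 tetraol
Product: 21 [(1S,3R,4S,6S,7R,8R,9R,11R)-3,11-bis(acetyloxy)-4-hydroxy-2,2,8-trimethyltetracyclo[6.2.1.0^1,6.0^7,9]undecan-6-yl]methyl acetate (CNP0111873.1)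
Conditions: Ac2O (3.3 equiv), pyridine, DMAP (5 mol %), CH2Cl2, 0 → 23 °C
Reagents that add atoms: acetic anhydride CC(=O)OC(C)=O
Why: Selective acylation acetylates the primary and the two accessible secondary hydroxyls, whereas the axial C4 hydroxyl, flanked by the syn-axial acetoxymethyl and methyl groups (the situation of a steroid 11β-hydroxyl), stays free.

**Compound list**
1 | isobutyronitrile | CC(C)C#N | starting material
2 | 3-methylcyclopent-2-en-1-one | CC1=CC(=O)CC1 | starting material
3 | lithiated isobutyronitrile | [Li]C(C)(C)C#N | intermediate (not isolated)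
4 | lithium 1-(2-cyanopropan-2-yl)-3-methylcyclopent-2-en-1-olate | [Li]OC1(C=C(C)CC1)C(C)(C)C#N | intermediate (not isolated)
5 | 2-methyl-2-[3-methyl-1-(triethylsilyloxy)cyclopent-2-en-1-yl]propanenitrile, racemic | CC[Si](CC)(CC)OC1(C=C(C)CC1)C(C)(C)C#N | intermediate
6 | N-(diisobutylaluminio) aldimine of 7 | CC(C)C[Al](CC(C)C)N=CC(C)(C)C1(O[Si](CC)(CC)CC)C=C(C)CC1 | intermediate (not isolated)
7 | 2-methyl-2-[3-methyl-1-(triethylsilyloxy)cyclopent-2-en-1-yl]propanal | O=CC(C)(C)C1(O[Si](CC)(CC)CC)C=C(C)CC1 | intermediate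
8 | vinylmagnesium bromide | C=C[Mg]Br | starting material
9 | 4-methyl-4-[3-methyl-1-(triethylsilyloxy)cyclopent-2-en-1-yl]pent-1-en-3-ol, racemic at C3 | C=CC(O)C(C)(C)C1(O[Si](CC)(CC)CC)C=C(C)CC1 | intermediate
10 | (1R)-2-methyl-2-[3-methyl-1-(triethylsilyloxy)cyclopent-2-en-1-yl]-1-[(2S)-oxiran-2-yl]propan-1-ol (erythro epoxy alcohol) | CC[Si](CC)(CC)OC1(C=C(C)CC1)C(C)(C)[C@@H](O)[C@@H]1CO1 | intermediate
11 | triethyl phosphonoacetate | CCOC(=O)CP(=O)(OCC)OCC | starting material
12 | ethyl glyoxylate | CCOC(=O)C=O | starting material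
13 | diethyl [(5S)-5-{(1R)-1-hydroxy-2-methyl-2-[3-methyl-1-(triethylsilyloxy)cyclopent-2-en-1-yl]propyl}-2-oxooxolan-3-yl]phosphonate (present as its sodium salt, both C3 epimers) | CCOP(=O)(OCC)C1C[C@H](OC1=O)[C@H](O)C(C)(C)C1(O[Si](CC)(CC)CC)C=C(C)CC1 | intermediate (not isolated)
14 | ethyl (2E)-2-[(5S)-5-{(1R)-1-hydroxy-2-methyl-2-[3-methyl-1-(triethylsilyloxy)cyclopent-2-en-1-yl]propyl}-2-oxooxolan-3-ylidene]acetate | CCOC(=O)/C=C1\C[C@H](OC1=O)[C@H](O)C(C)(C)C1(O[Si](CC)(CC)CC)C=C(C)CC1 | intermediate
15 | ethyl (2E)-2-[(5S)-5-{(1R)-1-hydroxy-2-methyl-2-(3-methylcyclopenta-1,3-dien-1-yl)propyl}-2-oxooxolan-3-ylidene]acetate (in equilibrium with its 1,5-hydrogen-shift isomers) | CCOC(=O)/C=C1\C[C@H](OC1=O)[C@H](O)C(C)(C)C1=CC(C)=CC1 | intermediate (not isolated)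
16 | ethyl 6-carboxy-3,4-dihydroxy-2,2,9-trimethyltricyclo[6.2.1.0^1,6]undec-9-ene-7-carboxylate 6,4-lactone; 7-CO2Et endo, lactone carbonyl exo, C5 methylene endo, 3-OH cis to the lactone oxygen | O=C4[C@]12C[C@H](O4)[C@H](O)C(C)(C)[C@]13C[C@H]([C@H]2C(=O)OCC)C(C)=C3 | intermediate
17 | dilithium 3,4-dihydroxy-2,2,9-trimethyltricyclo[6.2.1.0^1,6]undec-9-ene-6,7-dicarboxylate (configuration as in 16) | [Li+].[Li+].[O-]C(=O)[C@]12C[C@H](O)[C@H](O)C(C)(C)[C@]13C[C@H]([C@H]2C([O-])=O)C(C)=C3 | intermediate (not isolated)
18 | 6-carboxy-3,4-dihydroxy-2,2,9-trimethyltricyclo[6.2.1.0^1,6]undec-9-ene-7-carboxylic acid 6,4-lactone (configuration as in 16) | O=C4[C@]12C[C@H](O4)[C@H](O)C(C)(C)[C@]13C[C@H]([C@H]2C(O)=O)C(C)=C3 | intermediate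
19 | 11-(acetyloxy)-3,4-dihydroxy-2,2,8-trimethyltetracyclo[6.2.1.0^1,6.0^7,9]undecane-6-carboxylic acid 6,4-lactone; all stereocentres as in 21, 11-OAc syn to C10 | O=C4[C@]12C[C@H](O4)[C@H](O)C(C)(C)[C@]13C[C@@H]1[C@H]2[C@]1(C)[C@H]3OC(C)=O | intermediate
20 | (1S,3R,4S,6S,7R,8R,9R,10R)-6-(hydroxymethyl)-2,2,9-trimethyltetracyclo[6.2.1.0^1,6.0^7,9]undecane-3,4,10-triol | OC[C@]12C[C@H](O)[C@H](O)C(C)(C)[C@]13C[C@@H]1[C@H]2[C@]1(C)[C@H]3O | intermediate
21 | [(1S,3R,4S,6S,7R,8R,9R,11R)-3,11-bis(acetyloxy)-4-hydroxy-2,2,8-trimethyltetracyclo[6.2.1.0^1,6.0^7,9]undecan-6-yl]methyl acetate | CC(=O)OC[C@]12C[C@H](O)[C@H](OC(C)=O)C(C)(C)[C@]13C[C@@H]1[C@H]2[C@]1(C)[C@H]3OC(C)=O | target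

**Step count and risks**
Total steps: 10. Longest linear sequence: 10 (fully linear, 1/2 → 21).

Most likely to fail:

Step 6 (diene release and intramolecular Diels–Alder). The cation formed on ionisation could fragment or be trapped. The cycloaddition could also give the tether-exo adduct, or react through the 4-methyl diene tautomer. If the acid-triggered release is the problem, the route changes how the diene is made. Starting from 14, Bu4NF buffered with AcOH removes the silyl group to give tertiary allylic alcohol F3. F3 is dehydrated under neutral conditions with Martin sulfurane, which reacts with the tertiary but not the hindered secondary hydroxyl. This gives diene 15 directly, and warming converts it to 16, where the route is rejoined. This fallback does not correct a wrong endo/exo outcome.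

Step 8 (decarboxylative cation closure). The delocalised cation could be captured at C9 instead of C11, or intercepted by the lactone carbonyl. The fallback closes the cyclopropane anionically. Starting from 16, m-CPBA epoxidises the trisubstituted alkene from the exo face to give epoxide F4. KN(SiMe3)2 then forms the ester enolate at C7, which opens the epoxide at the methyl-bearing carbon from the endo side (3-exo-tet). This gives nortricyclanol ester F5, with the C11 hydroxyl already syn to C10. LiOH gives cyclopropane acid F6. F6 is converted with N-hydroxypyridine-2-thione and dicyclohexylcarbodiimide into Barton ester F7, which is reduced with t-BuSH under irradiation to lactone diol F8. F8 is reduced with LiAlH4 as in step 9, and the route is rejoined at 20.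

Step 4 (kinetic resolution of a very hindered carbinol). The reaction may be slow or poorly selective, and the yield is capped at 50 %. The fallback replaces resolution by asymmetric reduction. Starting from 9, Dess–Martin periodinane gives vinyl ketone F1. Reduction with (R)-2-methyl-CBS-oxazaborolidine and catecholborane, with the tert-alkyl group as the large substituent, gives (3S)-allylic alcohol F2. F2 is epoxidised under the step 4 conditions, now a matched reaction run to full conversion, and the route is rejoined at 10.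

**Further compounds**
F1 | step 4 | 4-methyl-4-[3-methyl-1-(triethylsilyloxy)cyclopent-2-en-1-yl]pent-1-en-3-one | C=CC(=O)C(C)(C)C1(O[Si](CC)(CC)CC)C=C(C)CC1
F2 | step 4 | (3S)-4-methyl-4-[3-methyl-1-(triethylsilyloxy)cyclopent-2-en-1-yl]pent-1-en-3-ol | C=C[C@H](O)C(C)(C)C1(O[Si](CC)(CC)CC)C=C(C)CC1
F3 | step 6 | ethyl (2E)-2-[(5S)-5-{(1R)-1-hydroxy-2-(1-hydroxy-3-methylcyclopent-2-en-1-yl)-2-methylpropyl}-2-oxooxolan-3-ylidene]acetate | CCOC(=O)/C=C1\C[C@H](OC1=O)[C@H](O)C(C)(C)C1(O)C=C(C)CC1
F4 | step 8 | exo-9,10-epoxide of 16 | O=C4[C@]12C[C@H](O4)[C@H](O)C(C)(C)[C@]13C[C@H]([C@H]2C(=O)OCC)[C@]5(C)[C@H]3O5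
F5 | step 8 | ethyl 6-carboxy-3,4,11-trihydroxy-2,2,8-trimethyltetracyclo[6.2.1.0^1,6.0^7,9]undecane-7-carboxylate 6,4-lactone (11-OH syn to C10) | O=C4[C@]12C[C@H](O4)[C@H](O)C(C)(C)[C@]13C[C@@H]1[C@@]2(C(=O)OCC)[C@]1(C)[C@H]3O
F6 | step 8 | 6-carboxy-3,4,11-trihydroxy-2,2,8-trimethyltetracyclo[6.2.1.0^1,6.0^7,9]undecane-7-carboxylic acid 6,4-lactone | O=C4[C@]12C[C@H](O4)[C@H](O)C(C)(C)[C@]13C[C@@H]1[C@@]2(C(O)=O)[C@]1(C)[C@H]3O
F7 | step 8 | 2-thioxopyridin-1(2H)-yl ester (Barton ester) of F6 | O=C4[C@]12C[C@H](O4)[C@H](O)C(C)(C)[C@]13C[C@@H]1[C@@]2(C(=O)ON5C=CC=CC5=S)[C@]1(C)[C@H]3O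
F8 | step 8 | 3,4,11-trihydroxy-2,2,8-trimethyltetracyclo[6.2.1.0^1,6.0^7,9]undecane-6-carboxylic acid 6,4-lactone (deacetyl 19) | O=C4[C@]12C[C@H](O4)[C@H](O)C(C)(C)[C@]13C[C@@H]1[C@H]2[C@]1(C)[C@H]3O
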